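## Retrosynthetic overview

1. Labels: the upper isoflavone is ring A (chlorinated benzo ring), ring C (pyranone) and ring B' (para-phenylene, C1'–C6'). The lower isoflavone is ring D (benzo ring, C4a''–C8a''), ring E (pyranone) and ring G (4-hydroxyphenyl). Feature: the halves meet only at the oxygen linking C4' of ring B' to C8'' of ring D. C8'' is wedged between the oxygen-bearing carbons C7'' and C8a'', so C–O coupling at C8'' is unattractive.
2. Key disconnection: the C8''–O bond is carried from the start as a phenol oxygen, and ring B' is assembled on it. An aryl ethynyl ether supplies C3' and C4'. Methyl coumalate supplies the other four ring carbons and the ester carbon on C1'. A [4+2] cycloaddition and loss of CO2 form C2'–C3' and C4'–C5'.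
3. The ester carbon becomes C3 of ring C. The future C4 is added by reduction, chlorination and Pd-catalysed methoxycarbonylation, and the arylacetic acid stays masked as its methyl ester.
4. The aryl ketone bonds C4''–C4a'' and C4–C4a come from ortho-acylations in BF3·OEt2. Ring D is debenzylated and acylated first with 4-methoxyphenylacetic acid, which brings ring G, deactivates ring D and keeps hydrogenolysis away from chlorine. The freed acid then acylates 2-chloro-3,5-dimethoxyphenol (ring A).
5. Ring order: D (purchased) → B' (built) → G and A (brought in intact) → E and C (closed together with DMF-DMA). Five O-methyl groups are removed last.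

Key step: step 5

Remark: the target has no stereocentre, and rotation about the diaryl ether and aryl–chromenone bonds is taken as free, so no stereocontrol is planned.

## Route

Step 1
Reactants: 1 2-hydroxy-4,6-dimethoxybenzaldehyde
Product: 2 2-(benzyloxy)-4,6-dimethoxybenzaldehyde
Conditions: BnBr, K2CO3, DMF, 60 °C
Reagents that add atoms: benzyl bromide, BrCc1ccccc1
Why: Williamson ether synthesis on the only free phenol; the benzyl group marks the oxygen that becomes O1'' and can later be removed by hydrogenolysis without touching the methyl ethers.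

Step 2
Reactants: 2 2-(benzyloxy)-4,6-dimethoxybenzaldehyde
Product: 4 2-(benzyloxy)-4,6-dimethoxyphenol, via aryl formate 3 (not isolated)
Conditions: mCPBA, CH2Cl2, 0 °C to rt; aq NaHCO3 wash; then K2CO3 (cat.), MeOH, rt, Ar
Reagents that add atoms: 3-chloroperoxybenzoic acid, O=C(OO)c1cccc(Cl)c1
Why: Baeyer–Villiger (Dakin-type) oxidation in which the very electron-rich trialkoxyaryl group migrates in preference to hydride, and base-catalysed methanolysis of the formate frees the phenol whose oxygen is the future ether oxygen on C8''.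

Step 3
Reactants: 4 2-(benzyloxy)-4,6-dimethoxyphenol; 5 trichloroethylene
Product: 7 1-(benzyloxy)-2-{[(E)-1,2-dichloroethenyl]oxy}-3,5-dimethoxybenzene, via dichloroacetylene 6 (not isolated)
Conditions: K2CO3, DMF, 70 °C, Ar
Reagents that add atoms: none
Why: Dehydrochlorination of trichloroethylene followed by anti addition of the phenoxide to the slim, linear chloroalkyne (the standard entry to aryl 1,2-dichlorovinyl ethers), an event little affected by the two ortho substituents.

Step 4
Reactants: 7 1-(benzyloxy)-2-{[(E)-1,2-dichloroethenyl]oxy}-3,5-dimethoxybenzene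
Product: 10 1-(benzyloxy)-2-(ethynyloxy)-3,5-dimethoxybenzene, via chloroethynyl ether 8 (not isolated), via lithium acetylide 9 (not isolated)
Conditions: n-BuLi (2.3 equiv), Et2O–THF, −78 to −40 °C; H2O quench at −78 °C; cold extractive work-up, used at once
Reagents that add atoms: none
Why: Elimination route to ynol ethers, in which the first n-BuLi removes the vinylic proton and LiCl leaves, the second exchanges the alkynyl chlorine for lithium and water protonates the acetylide; at low temperature these events outrun ring lithiation and benzyl ether rearrangement.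

Step 5
Reactants: 10 1-(benzyloxy)-2-(ethynyloxy)-3,5-dimethoxybenzene; 11 methyl coumalate
Product: 13 methyl 4-[2-(benzyloxy)-4,6-dimethoxyphenoxy]benzoate, via bridged lactone 12 (not isolated)
Conditions: 11 (1.5 equiv), toluene, 110 °C, sealed tube, Ar
Reagents that add atoms: none
Why: This is an inverse-electron-demand Diels–Alder reaction followed by retro-[4+2] loss of CO2, in which the ester-lowered LUMO of the pyrone diene (C3=C4–C5=C6) meets the oxygen-raised HOMO of ynol ether 10. Bonding is led by the nucleophilic terminal alkyne carbon attacking pyrone C6 (β to the ester, δ to the lactone carbonyl) while the oxygen-bearing alkyne carbon closes on C3, which forms C2'–C3' and C4'–C5' and places the ester para to the aryloxy group, the one selectivity the step needs. Ring B' is closed by intermolecular [4+2] annulation of four pyrone carbons and two alkyne carbons, and because the dienophile is an alkyne, lactone 12 becomes aromatic directly on extrusion of CO2, with no elimination that could expel the aryloxy group. The two bridgehead stereocentres of racemic 12 are tied to each other by the bicycle and vanish on aromatisation, so no stereocontrol is required. The closest known reactions are the cycloadditions of methyl coumalate with alkoxyalkynes, enol ethers and ketene acetals that give para-substituted benzoates; the present aryl ynol ether belongs to that class but is a weaker donor, and its ortho groups lie away from the linear C≡C–H terminus yet may call for more heat. The aryl group offers no sp3 β-hydrogen, so the retro-ene path to a ketene that limits alkyl ynol ethers on heating is closed.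

Step 6
Reactants: 13 methyl 4-[2-(benzyloxy)-4,6-dimethoxyphenoxy]benzoate
Product: 14 {4-[2-(benzyloxy)-4,6-dimethoxyphenoxy]phenyl}methanol
Conditions: LiAlH4, THF, 0 °C
Reagents that add atoms: none
Why: Hydride reduction of the benzoate ester to the benzylic alcohol; all ether groups are inert to LiAlH4.

Step 7
Reactants: 14 {4-[2-(benzyloxy)-4,6-dimethoxyphenoxy]phenyl}methanol
Product: 15 1-(benzyloxy)-2-[4-(chloromethyl)phenoxy]-3,5-dimethoxybenzene
Conditions: SOCl2, pyridine, CH2Cl2, 0 °C
Reagents that add atoms: thionyl chloride, O=S(Cl)Cl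
Why: Darzens halogenation through the chlorosulfite; pyridine takes up HCl so that the activated benzylic chloride is not ionised next to the nucleophilic ring D.

Step 8
Reactants: 15 1-(benzyloxy)-2-[4-(chloromethyl)phenoxy]-3,5-dimethoxybenzene
Product: 16 methyl 2-{4-[2-(benzyloxy)-4,6-dimethoxyphenoxy]phenyl}acetate
Conditions: CO (1 atm), PdCl2(PPh3)2 (cat.), i-Pr2NEt, MeOH–THF, 55 °C
Reagents that add atoms: carbon monoxide, [C-]#[O+]; methanol, CO
Why: Palladium-catalysed methoxycarbonylation of a benzylic chloride (oxidative addition to zerovalent palladium formed in situ, CO insertion, methanolysis) adds the carbon that becomes C4 and delivers the acid in masked form.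

Step 9
Reactants: 16 methyl 2-{4-[2-(benzyloxy)-4,6-dimethoxyphenoxy]phenyl}acetate
Product: 17 methyl 2-[4-(2-hydroxy-4,6-dimethoxyphenoxy)phenyl]acetate
Conditions: H2 (1 atm), 10% Pd/C, EtOAc–MeOH, rt
Reagents that add atoms: none
Why: Hydrogenolysis of the benzyl ether, done before any chlorine is in the molecule so that hydrodechlorination cannot occur; the diaryl ether, methyl ethers and ester are inert.

Step 10
Reactants: 17 methyl 2-[4-(2-hydroxy-4,6-dimethoxyphenoxy)phenyl]acetate; 18 4-methoxyphenylacetic acid
Product: 19 methyl 2-[4-(2-hydroxy-4,6-dimethoxy-3-[(4-methoxyphenyl)acetyl]phenoxy)phenyl]acetate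
Conditions: 18 (2 equiv), BF3·OEt2 (solvent), 80 °C; aq NaOAc work-up
Reagents that add atoms: none
Why: Friedel–Crafts acylation of a phenol by an arylacetic acid in BF3·OEt2 (the standard deoxybenzoin synthesis); Lewis acid coordination at the phenol oxygen steers the acyl group to the only free ortho carbon, which is also para to a methoxy group, the other free carbon is shielded between two methoxy groups, and the methyl ester is not an acyl donor here.

Step 11
Reactants: 19 methyl 2-[4-(2-hydroxy-4,6-dimethoxy-3-[(4-methoxyphenyl)acetyl]phenoxy)phenyl]acetate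
Product: 20 2-[4-(2-hydroxy-4,6-dimethoxy-3-[(4-methoxyphenyl)acetyl]phenoxy)phenyl]acetic acid
Conditions: LiOH, THF–H2O, rt; then 1 M HCl
Reagents that add atoms: lithium hydroxide, [Li+].[OH-]
Why: Saponification of an unhindered methyl arylacetate; the ortho-hydroxy ketone only forms its phenoxide and is recovered on acidification.

Step 12
Reactants: 21 3,5-dimethoxyphenol
Product: 22 2-chloro-3,5-dimethoxyphenol
Conditions: SO2Cl2 (1 equiv), CHCl3, 0 °C to rt
Reagents that add atoms: sulfuryl chloride, O=S(=O)(Cl)Cl
Why: Electrophilic aromatic chlorination; the two equivalent carbons ortho to OH and para to OMe are favoured statistically and sterically over the carbon between the methoxy groups, one equivalent of reagent limits dichlorination, and the 4-chloro isomer is removed by chromatography or crystallisation.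

Step 13
Reactants: 20 2-[4-(2-hydroxy-4,6-dimethoxy-3-[(4-methoxyphenyl)acetyl]phenoxy)phenyl]acetic acid; 22 2-chloro-3,5-dimethoxyphenol
Product: 23 1-(3-chloro-2-hydroxy-4,6-dimethoxyphenyl)-2-[4-(2-hydroxy-4,6-dimethoxy-3-[(4-methoxyphenyl)acetyl]phenoxy)phenyl]ethan-1-one
Conditions: 22 (2 equiv), BF3·OEt2 (solvent), 85 °C; aq NaOAc work-up
Reagents that add atoms: none
Why: Second Friedel–Crafts acylation in BF3·OEt2; ring D of 20 now carries an electron-withdrawing ketone and is deactivated, so the acid acylates the excess phenol 22 at its free ortho carbon rather than another molecule of itself.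

Step 14
Reactants: 23 1-(3-chloro-2-hydroxy-4,6-dimethoxyphenyl)-2-[4-(2-hydroxy-4,6-dimethoxy-3-[(4-methoxyphenyl)acetyl]phenoxy)phenyl]ethan-1-one
Product: 25 8-chloro-3-(4-{[5,7-dimethoxy-3-(4-methoxyphenyl)-4-oxo-4H-chromen-8-yl]oxy}phenyl)-5,7-dimethoxy-4H-chromen-4-one, via bis-enaminone 24 (not isolated)
Conditions: DMF-DMA (excess), toluene, 95 °C
Reagents that add atoms: N,N-dimethylformamide dimethyl acetal, COC(OC)N(C)C
Why: Formamide acetal condensation at both activated methylene groups and addition–elimination of each neighbouring phenol with loss of dimethylamine (the DMF-DMA isoflavone synthesis) close rings C and E; each ketone has a single ortho hydroxyl, so chlorine stays on C8 and the aryloxy group on C8''.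

Step 15
Reactants: 25 8-chloro-3-(4-{[5,7-dimethoxy-3-(4-methoxyphenyl)-4-oxo-4H-chromen-8-yl]oxy}phenyl)-5,7-dimethoxy-4H-chromen-4-one
Product: 26 8-chloro-3-(4-{[5,7-dihydroxy-3-(4-hydroxyphenyl)-4-oxo-4H-chromen-8-yl]oxy}phenyl)-5,7-dihydroxy-4H-chromen-4-one (bisoflavolin I)
Conditions: BBr3 (excess), CH2Cl2, −78 °C to rt; then H2O
Reagents that add atoms: none
Why: Lewis acid ether cleavage in which BBr3 binds each methoxy oxygen and bromide removes the methyl group by SN2; the aryl–O–aryl and aryl–Cl bonds have no such path, and the anhydrous, cold medium avoids the ring opening and reclosure (Wessely–Moser type) that could move substituents from C8 to C6.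

## Compound list

1 | 2-hydroxy-4,6-dimethoxybenzaldehyde | COc1cc(O)c(C=O)c(OC)c1 | starting material
2 | 2-(benzyloxy)-4,6-dimethoxybenzaldehyde | COc1cc(OCc2ccccc2)c(C=O)c(OC)c1 | intermediate
3 | 2-(benzyloxy)-4,6-dimethoxyphenyl formate | COc1cc(OCc2ccccc2)c(OC=O)c(OC)c1 | intermediate
4 | 2-(benzyloxy)-4,6-dimethoxyphenol | COc1cc(OCc2ccccc2)c(O)c(OC)c1 | intermediate
5 | trichloroethylene | ClC=C(Cl)Cl | starting material
6 | dichloroacetylene | ClC#CCl | intermediate
7 | 1-(benzyloxy)-2-{[(E)-1,2-dichloroethenyl]oxy}-3,5-dimethoxybenzene | Cl/C=C(Cl)\Oc1c(OC)cc(OC)cc1OCc1ccccc1 | intermediate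
8 | 1-(benzyloxy)-2-[(chloroethynyl)oxy]-3,5-dimethoxybenzene | ClC#COc1c(OC)cc(OC)cc1OCc1ccccc1 | intermediate
9 | lithium [2-(benzyloxy)-4,6-dimethoxyphenoxy]acetylide | [Li]C#COc1c(OC)cc(OC)cc1OCc1ccccc1 | intermediate
10 | 1-(benzyloxy)-2-(ethynyloxy)-3,5-dimethoxybenzene | C#COc1c(OC)cc(OC)cc1OCc1ccccc1 | intermediate
11 | methyl coumalate (methyl 2-oxo-2H-pyran-5-carboxylate) | COC(=O)c1ccc(=O)oc1 | starting material
12 | methyl 8-[2-(benzyloxy)-4,6-dimethoxyphenoxy]-3-oxo-2-oxabicyclo[2.2.2]octa-5,7-diene-6-carboxylate (racemic, one enantiomer drawn) | O=C1O[C@@H]2C=C(Oc3c(OC)cc(OC)cc3OCc3ccccc3)[C@H]1C=C2C(=O)OC | intermediate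
13 | methyl 4-[2-(benzyloxy)-4,6-dimethoxyphenoxy]benzoate | COC(=O)c1ccc(Oc2c(OC)cc(OC)cc2OCc2ccccc2)cc1 | intermediate
14 | {4-[2-(benzyloxy)-4,6-dimethoxyphenoxy]phenyl}methanol | OCc1ccc(Oc2c(OC)cc(OC)cc2OCc2ccccc2)cc1 | intermediate
15 | 1-(benzyloxy)-2-[4-(chloromethyl)phenoxy]-3,5-dimethoxybenzene | ClCc1ccc(Oc2c(OC)cc(OC)cc2OCc2ccccc2)cc1 | intermediate
16 | methyl 2-{4-[2-(benzyloxy)-4,6-dimethoxyphenoxy]phenyl}acetate | COC(=O)Cc1ccc(Oc2c(OC)cc(OC)cc2OCc2ccccc2)cc1 | intermediate
17 | methyl 2-[4-(2-hydroxy-4,6-dimethoxyphenoxy)phenyl]acetate | COC(=O)Cc1ccc(Oc2c(OC)cc(OC)cc2O)cc1 | intermediate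
18 | 4-methoxyphenylacetic acid | COc1ccc(CC(=O)O)cc1 | starting material
19 | methyl 2-[4-(2-hydroxy-4,6-dimethoxy-3-[(4-methoxyphenyl)acetyl]phenoxy)phenyl]acetate | COC(=O)Cc1ccc(Oc2c(OC)cc(OC)c(C(=O)Cc3ccc(OC)cc3)c2O)cc1 | intermediate
20 | 2-[4-(2-hydroxy-4,6-dimethoxy-3-[(4-methoxyphenyl)acetyl]phenoxy)phenyl]acetic acid | OC(=O)Cc1ccc(Oc2c(OC)cc(OC)c(C(=O)Cc3ccc(OC)cc3)c2O)cc1 | intermediate
21 | 3,5-dimethoxyphenol | COc1cc(O)cc(OC)c1 | starting material
22 | 2-chloro-3,5-dimethoxyphenol | COc1cc(O)c(Cl)c(OC)c1 | intermediate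
23 | 1-(3-chloro-2-hydroxy-4,6-dimethoxyphenyl)-2-[4-(2-hydroxy-4,6-dimethoxy-3-[(4-methoxyphenyl)acetyl]phenoxy)phenyl]ethan-1-one | COc1cc(OC)c(C(=O)Cc2ccc(Oc3c(OC)cc(OC)c(C(=O)Cc4ccc(OC)cc4)c3O)cc2)c(O)c1Cl | intermediate
24 | bis-enaminone of 23 (each CH2 turned into C=CH–NMe2; push–pull alkenes, geometry labile and not defined) | COc1cc(OC)c(C(=O)C(=CN(C)C)c2ccc(Oc3c(OC)cc(OC)c(C(=O)C(=CN(C)C)c4ccc(OC)cc4)c3O)cc2)c(O)c1Cl | intermediate
25 | 8-chloro-3-(4-{[5,7-dimethoxy-3-(4-methoxyphenyl)-4-oxo-4H-chromen-8-yl]oxy}phenyl)-5,7-dimethoxy-4H-chromen-4-one | O=c1c(-c2ccc(Oc3c(OC)cc(OC)c4c(=O)c(-c5ccc(OC)cc5)coc34)cc2)coc2c(Cl)c(OC)cc(OC)c12 | intermediate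
26 | bisoflavolin I, 8-chloro-3-(4-{[5,7-dihydroxy-3-(4-hydroxyphenyl)-4-oxo-4H-chromen-8-yl]oxy}phenyl)-5,7-dihydroxy-4H-chromen-4-one | O=c1c(-c2ccc(Oc3c(O)cc(O)c4c(=O)c(-c5ccc(O)cc5)coc34)cc2)coc2c(Cl)c(O)cc(O)c12 | target

## Step count and risks

Total step count: 15. Longest linear sequence: 14 (steps 1–11 and 13–15, from 1 to 26). Step 12 is a one-step side branch.

**Risk 1, step 5.**
- The ynol ether may polymerise or hydrate before it meets the pyrone.
- The weak aryloxy donor and the ortho groups may slow the cycloaddition until pyrone dimerisation takes over.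
- The orientation may leak towards the meta benzoate.

The fallback sets out from phenol 4 and gives up building ring B'. The ring D oxygen acts as nucleophile in a nucleophilic aromatic substitution on 4-fluorobenzaldehyde (K2CO3, DMAc, 130 °C, Ar). This should give 4-[2-(benzyloxy)-4,6-dimethoxyphenoxy]benzaldehyde F1. C8'' is still never the site of substitution. Reduction with NaBH4 in MeOH returns to the route at alcohol 14.

**Risk 2, step 13.**
- Acylation of the chlorine-deactivated phenol may be slow.
- Attack may occur at the carbon between the two methoxy groups.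
- Prolonged heating may cleave the methyl ether next to the new ketone. That would create a second ortho hydroxyl and blur the later ring closure.

The fallback sets out from acid 20 and phenol 22. They are first joined through oxygen (EDC·HCl, DMAP, CH2Cl2, rt) to give 2-chloro-3,5-dimethoxyphenyl 2-[4-(2-hydroxy-4,6-dimethoxy-3-[(4-methoxyphenyl)acetyl]phenoxy)phenyl]acetate F2. The hindered, hydrogen-bonded ring D phenol should stay out of this coupling. A TiCl4-mediated Fries rearrangement (1,2-dichloroethane, rt to 60 °C) then moves the acyl group to the free ortho carbon and returns to the route at 23.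

**Risk 3, step 10.**
- Acylation may go to the wrong ring D carbon.
- The water formed may partly hydrolyse the methyl ester, which would then take part as an acyl donor and cause oligomerisation.
- The methyl ether beside the new ketone may be lost.

The fallback sets out from phenol 17 and installs the carbonyl carbon by a strictly ortho-selective route. Casnati–Skattebøl formylation through the magnesium phenoxide (MgCl2, Et3N, paraformaldehyde, MeCN, reflux) should give methyl 2-[4-(3-formyl-2-hydroxy-4,6-dimethoxyphenoxy)phenyl]acetate F3. Addition of 4-methoxybenzylmagnesium chloride (2 equiv, THF, −78 °C), where the aldehyde reacts ahead of the ester, should give racemic methyl 2-[4-(2-hydroxy-3-[1-hydroxy-2-(4-methoxyphenyl)ethyl]-4,6-dimethoxyphenoxy)phenyl]acetate F4. Oxidation of the benzylic alcohol with MnO2 in CH2Cl2 under neutral conditions returns to the route at 19.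

## Further compounds

F1 | step 5 | 4-[2-(benzyloxy)-4,6-dimethoxyphenoxy]benzaldehyde | O=Cc1ccc(Oc2c(OC)cc(OC)cc2OCc2ccccc2)cc1
F2 | step 13 | 2-chloro-3,5-dimethoxyphenyl 2-[4-(2-hydroxy-4,6-dimethoxy-3-[(4-methoxyphenyl)acetyl]phenoxy)phenyl]acetate | COc1cc(OC)c(Cl)c(OC(=O)Cc2ccc(Oc3c(OC)cc(OC)c(C(=O)Cc4ccc(OC)cc4)c3O)cc2)c1
F3 | step 10 | methyl 2-[4-(3-formyl-2-hydroxy-4,6-dimethoxyphenoxy)phenyl]acetate | COC(=O)Cc1ccc(Oc2c(OC)cc(OC)c(C=O)c2O)cc1
F4 | step 10 | methyl 2-[4-(2-hydroxy-3-[1-hydroxy-2-(4-methoxyphenyl)ethyl]-4,6-dimethoxyphenoxy)phenyl]acetate (racemic) | COC(=O)Cc1ccc(Oc2c(OC)cc(OC)c(C(O)Cc3ccc(OC)cc3)c2O)cc1
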